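In a one-step world each initiator begins one chain and the average chain length follows from the charges, but this flask has a second fate for its initiator.

free monomer 0.30 M; initiator 0.60 mM; time 2.0 h

    free monomer + living end → monomer in chains + living end, rate k1*[living end]*[free monomer] (k1 = 0.99 M⁻¹ s⁻¹)
    free monomer + initiator → living end + monomer in chains (k2 = 0.016 M⁻¹ s⁻¹)
    2 free monomer → homo dimer (k3 = 3.8 × 10⁻⁶ M⁻¹ s⁻¹)
    initiator → spent initiator (k4 = 0.0060 s⁻¹)

- average number of monomer units in a chain (chains begun, living or dead) at 2.0 h
- part of the free monomer that has reacted at 2.0 h

- in percentages every species weighs as the free monomer in it: one homo dimer counts as two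
- a doubled species enters its step squared and goes two at a time
- the average divides the monomer in chains by the number of chains begun, living and dead together
- run time (flask): 2.0 h

The bench rule divides monomer reacted by initiator charged, which gives 500 units per chain at full reaction of the free monomer. That rule stops holding where initiator decay competes with starting. At the charge, starting runs at 0.00480 s⁻¹ per initiator, a pseudo-first-order rate. Decay, at 0.0060 s⁻¹, is faster than that, a ratio of 1.25.

The quantity to carry is therefore the starting share (initiator efficiency), the starting rate divided by the sum of starting and decay rates: 44.4%. My reckoning holds free monomer at its charge in this share and so has 0.267 mM of living ends, which consume free monomer at 2.64 × 10⁻⁴ s⁻¹, a mean time of 3790 s. Initiator lasts about 92.6 s on average, far less than that mean time, so holding free monomer at its charge is fair for the share. Dimer formation, at 2.28 × 10⁻⁶ s⁻¹, is far slower than that. This gives 85.1% reacted and 957 units per chain, where the bench rule at that conversion gives 425.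

The forecast gives 950 (range 900 to 1000) and 84.6% (range 83% to 86%), both slightly lower than my reckoning, reasoning that “about 44% of the initiator starts chains”.

The simulated flask gives 954 units per chain and 84.6% reacted, with living end at 2.65 × 10⁻⁴ M and spent initiator at 3.35 × 10⁻⁴ M after 2.00 h, so the reading of living ends is 44.1% of the initiator charged. The neighbour flask with 0.18 M of free monomer starts at 0.00288 s⁻¹ per initiator, so its starting share is 32.4%, or 0.195 mM of living ends, and that flask reads 1.93 × 10⁻⁴ M, with 74.4% reacted and 690 units per chain.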